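**Strategy.** The chroman is cut across the dihydropyran ring at C3–C4 and O1–C8a. This exposes a hidden mirror plane in the benzene ring: C8a is flanked by C4a and C8, so C4 and the C8 methyl are the two equivalent methyl groups of a 4-fluoro-3,5-dimethylphenol ether. In one operation a benzylic potassium species from that arene opens an enantiopure 2,2-disubstituted epoxide carrying the whole farnesyl-derived chain (C3–C4), and the tertiary alkoxide released displaces the flanked fluoride (O1–C8a). The C2 stereocentre comes from a Sharpless epoxidation and its C2–O1 bond is never broken. Cross-metathesis with methyl methacrylate then installs the E-enoic acid terminus.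

Key step: step 6

Assumption: 4-fluoro-3,5-dimethylphenol, (2E,6E)-farnesyl bromide, 2-methylprop-2-en-1-ol and methyl methacrylate are taken as purchasable; chroman numbering (O1, C2, C3, C4, C4a, C5–C8, C8a) is used throughout.

**Route**

Step 1
Reactants: 1 4-fluoro-3,5-dimethylphenol
Product: 2 2-fluoro-5-(methoxymethoxy)-1,3-dimethylbenzene
Conditions: NaH, MOMCl, DMF, 0 °C → rt
Reagents that add atoms: chloromethyl methyl ether (MOMCl), COCCl
Why: Williamson O-alkylation of the sodium phenoxide gives the MOM acetal, which should tolerate organopotassium bases, alkoxides and fluoride and is removed by dilute acid at the end.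

Step 2
Reactants: 3 2-methylprop-2-en-1-ol; 4 (2E,6E)-farnesyl bromide
Product: 6 (5E,9E)-6,10,14-trimethyl-2-methylidenepentadeca-5,9,13-trien-1-ol, via dilithiated methallyl alcohol 5 (not isolated)
Conditions: n-BuLi (2 equiv), TMEDA, Et2O, 0 °C → rt; then 4, THF, −78 °C → rt
Reagents that add atoms: none
Why: Double deprotonation (O–H, then allylic C–H) gives the O,C-dianion, whose carbon terminus should displace the primary allylic bromide by SN2 (dianion alkylation) without touching the E olefins.

Step 3
Reactants: 6 (5E,9E)-6,10,14-trimethyl-2-methylidenepentadeca-5,9,13-trien-1-ol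
Product: 7 [(2R)-2-[(3E,7E)-4,8,12-trimethyltrideca-3,7,11-trien-1-yl]oxiran-2-yl]methanol
Conditions: Ti(Oi-Pr)4 (cat.), D-(−)-diethyl tartrate (cat.), t-BuOOH, 4 Å MS, CH2Cl2, −20 °C
Reagents that add atoms: tert-butyl hydroperoxide, CC(C)(C)OO
Why: Katsuki–Sharpless asymmetric epoxidation is directed by the allylic hydroxyl, so only the methylidene olefin reacts, and the D-(−)-tartrate ligand should deliver oxygen to the face that gives the R quaternary carbon (the enantiomeric series to that obtained from allylic alcohols with L-(+)-tartrate).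

Step 4
Reactants: 7 [(2R)-2-[(3E,7E)-4,8,12-trimethyltrideca-3,7,11-trien-1-yl]oxiran-2-yl]methanol
Product: 8 (2R,5E,9E)-2,6,10,14-tetramethylpentadeca-5,9,13-triene-1,2-diol
Conditions: LiAlH4, THF, 0 °C → rt; aq. NaOH work-up
Reagents that add atoms: none
Why: Hydride opening of the epoxide (SN2) should occur at the unsubstituted CH2, which becomes the methyl group, while the C–O bond at the quaternary carbon is untouched, so the R tertiary carbinol is kept.

Step 5
Reactants: 8 (2R,5E,9E)-2,6,10,14-tetramethylpentadeca-5,9,13-triene-1,2-diol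
Product: 10 (2R)-2-methyl-2-[(3E,7E)-4,8,12-trimethyltrideca-3,7,11-trien-1-yl]oxirane, via primary monotosylate 9 (not isolated)
Conditions: NaH, N-tosylimidazole, THF, 0 °C → rt
Reagents that add atoms: none
Why: Selective sulfonylation of the primary alkoxide followed by intramolecular Williamson displacement (3-exo-tet) by the tertiary alkoxide closes the terminal epoxide; the stereocentre is not a reacting centre.

Step 6
Reactants: 2 2-fluoro-5-(methoxymethoxy)-1,3-dimethylbenzene; 10 (2R)-2-methyl-2-[(3E,7E)-4,8,12-trimethyltrideca-3,7,11-trien-1-yl]oxirane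
Product: 13 (2R)-6-(methoxymethoxy)-2,8-dimethyl-2-[(3E,7E)-4,8,12-trimethyltrideca-3,7,11-trien-1-yl]-3,4-dihydro-2H-chromene, via benzylic potassium reagent 11 (not isolated), via potassium alkoxide 12 (not isolated)
Conditions: 2 (1.5 equiv), n-BuLi, KOt-Bu, TMP(H), THF, −78 °C; then 10, −78 → 0 °C; then DMPU, 18-crown-6, 70 °C
Reagents that add atoms: none
Why: n-BuLi/KOt-Bu with TMP(H) as proton shuttle converts 2 into the thermodynamic benzylic potassium species 11 (either methyl, since the two are related by the mirror plane through C–F and C–OMOM), which attacks the unsubstituted CH2 of epoxide 10 in an SN2 opening to make the C3–C4 bond and the tertiary potassium alkoxide 12; when the medium is made dipolar and warmed, this alkoxide displaces fluoride at the adjacent ring carbon (intramolecular SNAr) to make the O1–C8a bond. The closest known reaction types are lateral metalation of ortho-fluorotoluenes with epoxide alkylation and the alkoxide SNAr cyclisation of 3-(2-fluoroaryl)propanols to chromans, here run in one flask. The dihydropyran ring closes in a 6-exo-trig ipso attack on the fluorine-bearing carbon (addition–elimination through a Meisenheimer-type transition state). No stereocentre is created: C2 arrives in epoxide 10 and none of its bonds is broken, so the R configuration is retained. The step needs benzylic instead of ring metalation (secured by amine-mediated equilibration and by ring C–H bonds wedged between OMOM and methyl), attack at the epoxide CH2 (the other carbon is quaternary) and ipso substitution only (the fluorine-bearing carbon has no ortho hydrogen, so no aryne can form); the para MOM-oxy group slows the closure, which is why a crown ether and heat are used.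

Step 7
Reactants: 13 (2R)-6-(methoxymethoxy)-2,8-dimethyl-2-[(3E,7E)-4,8,12-trimethyltrideca-3,7,11-trien-1-yl]-3,4-dihydro-2H-chromene; 14 methyl methacrylate
Product: 15 methyl (2E,6E,10E)-13-[(2R)-6-(methoxymethoxy)-2,8-dimethyl-3,4-dihydro-2H-chromen-2-yl]-2,6,10-trimethyltrideca-2,6,10-trienoate
Conditions: second-generation Hoveyda–Grubbs catalyst (5 mol%), methyl methacrylate (excess), CH2Cl2, 40 °C, N2 sweep
Reagents that add atoms: none
Why: Olefin cross-metathesis should exchange the terminal isopropylidene (the least hindered trisubstituted olefin, lost as volatile isobutene) for the methacrylate alkylidene and give the trisubstituted enoate as the thermodynamically preferred E isomer, the internal olefins with two chain substituents reacting more slowly.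

Step 8
Reactants: 15 methyl (2E,6E,10E)-13-[(2R)-6-(methoxymethoxy)-2,8-dimethyl-3,4-dihydro-2H-chromen-2-yl]-2,6,10-trimethyltrideca-2,6,10-trienoate
Product: 18 garcinoic acid [(2E,6E,10E)-13-[(2R)-6-hydroxy-2,8-dimethyl-3,4-dihydro-2H-chromen-2-yl]-2,6,10-trimethyltrideca-2,6,10-trienoic acid], via lithium carboxylate 16 (not isolated), via MOM-protected acid 17 (not isolated)
Conditions: LiOH, THF/H2O, 50 °C (degassed); then aq. HCl to pH 1, THF, 40 °C
Reagents that add atoms: lithium hydroxide, [Li+].[OH-]
Why: Saponification of the methyl ester (acyl substitution by hydroxide) followed in the same flask by acid hydrolysis of the MOM acetal should release the carboxylic acid and the phenol without affecting the chroman ether, the olefin geometry or the stereocentre.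

**Compound list**

1 | 4-fluoro-3,5-dimethylphenol | Cc1cc(O)cc(C)c1F | starting material
2 | 2-fluoro-5-(methoxymethoxy)-1,3-dimethylbenzene | COCOc1cc(C)c(F)c(C)c1 | intermediate
3 | 2-methylprop-2-en-1-ol | C=C(C)CO | starting material
4 | (2E,6E)-farnesyl bromide | CC(C)=CCC/C(C)=C/CC/C(C)=C/CBr | starting material
5 | dilithiated methallyl alcohol (formed in the flask) | [Li]OCC(=C)C[Li] | intermediate
6 | (5E,9E)-6,10,14-trimethyl-2-methylidenepentadeca-5,9,13-trien-1-ol | CC(C)=CCC/C(C)=C/CC/C(C)=C/CCC(=C)CO | intermediate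
7 | [(2R)-2-[(3E,7E)-4,8,12-trimethyltrideca-3,7,11-trien-1-yl]oxiran-2-yl]methanol | CC(C)=CCC/C(C)=C/CC/C(C)=C/CC[C@@]1(CO)CO1 | intermediate
8 | (2R,5E,9E)-2,6,10,14-tetramethylpentadeca-5,9,13-triene-1,2-diol | CC(C)=CCC/C(C)=C/CC/C(C)=C/CC[C@@](C)(O)CO | intermediate
9 | (2R,5E,9E)-2-hydroxy-2,6,10,14-tetramethylpentadeca-5,9,13-trien-1-yl 4-methylbenzenesulfonate (formed in the flask) | CC(C)=CCC/C(C)=C/CC/C(C)=C/CC[C@@](C)(O)COS(=O)(=O)c1ccc(C)cc1 | intermediate
10 | (2R)-2-methyl-2-[(3E,7E)-4,8,12-trimethyltrideca-3,7,11-trien-1-yl]oxirane | CC(C)=CCC/C(C)=C/CC/C(C)=C/CC[C@]1(C)CO1 | intermediate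
11 | [2-fluoro-5-(methoxymethoxy)-3-methylbenzyl]potassium (formed in the flask) | COCOc1cc(C)c(F)c(C[K])c1 | intermediate
12 | potassium (3R,6E,10E)-1-[2-fluoro-5-(methoxymethoxy)-3-methylphenyl]-3,7,11,15-tetramethylhexadeca-6,10,14-trien-3-olate (formed in the flask) | CC(C)=CCC/C(C)=C/CC/C(C)=C/CC[C@@](C)([O-])CCc1cc(OCOC)cc(C)c1F.[K+] | intermediate
13 | (2R)-6-(methoxymethoxy)-2,8-dimethyl-2-[(3E,7E)-4,8,12-trimethyltrideca-3,7,11-trien-1-yl]-3,4-dihydro-2H-chromene | CC(C)=CCC/C(C)=C/CC/C(C)=C/CC[C@]1(C)CCc2cc(OCOC)cc(C)c2O1 | intermediate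
14 | methyl methacrylate | C=C(C)C(=O)OC | starting material
15 | methyl (2E,6E,10E)-13-[(2R)-6-(methoxymethoxy)-2,8-dimethyl-3,4-dihydro-2H-chromen-2-yl]-2,6,10-trimethyltrideca-2,6,10-trienoate | COC(=O)/C(C)=C/CC/C(C)=C/CC/C(C)=C/CC[C@]1(C)CCc2cc(OCOC)cc(C)c2O1 | intermediate
16 | lithium (2E,6E,10E)-13-[(2R)-6-(methoxymethoxy)-2,8-dimethyl-3,4-dihydro-2H-chromen-2-yl]-2,6,10-trimethyltrideca-2,6,10-trienoate (formed in the flask) | [Li+].[O-]C(=O)/C(C)=C/CC/C(C)=C/CC/C(C)=C/CC[C@]1(C)CCc2cc(OCOC)cc(C)c2O1 | intermediate
17 | (2E,6E,10E)-13-[(2R)-6-(methoxymethoxy)-2,8-dimethyl-3,4-dihydro-2H-chromen-2-yl]-2,6,10-trimethyltrideca-2,6,10-trienoic acid (formed in the flask) | OC(=O)/C(C)=C/CC/C(C)=C/CC/C(C)=C/CC[C@]1(C)CCc2cc(OCOC)cc(C)c2O1 | intermediate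
18 | garcinoic acid, (2E,6E,10E)-13-[(2R)-6-hydroxy-2,8-dimethyl-3,4-dihydro-2H-chromen-2-yl]-2,6,10-trimethyltrideca-2,6,10-trienoic acid | OC(=O)/C(C)=C/CC/C(C)=C/CC/C(C)=C/CC[C@]1(C)CCc2cc(O)cc(C)c2O1 | target

**Step count.** Total: 8 steps. Longest linear sequence: 7 steps (steps 2 to 8); step 1 is a one-step side branch.

**Steps most likely to fail**

Step 6. Fluoride displacement on a ring that carries a para alkoxy donor may be slow. Base-mediated scrambling of the chain olefins or simple protonation of the alkoxide could then overtake ring closure, and ring metalation could compete with benzylic metalation. The fallback makes the two bonds separately and closes the aryl–oxygen bond by palladium catalysis; it sets out from epoxide 10 and comes back at 13. Commercial 4-chloro-3,5-dimethylphenol (Cc1cc(O)cc(C)c1Cl) would be protected (NaH, MOMCl, DMF) as 2-chloro-5-(methoxymethoxy)-1,3-dimethylbenzene F1. Metalation as in step 6 at −78 °C (the chloride has no ortho hydrogen and should not exchange at this temperature) should give the benzylic potassium reagent F2, which opens 10. Aqueous quench at 0 °C should give the chloro alcohol (3R,6E,10E)-1-[2-chloro-5-(methoxymethoxy)-3-methylphenyl]-3,7,11,15-tetramethylhexadeca-6,10,14-trien-3-ol F3. Intramolecular Buchwald–Hartwig etherification (Pd(OAc)2, 2-(di-tert-butylphosphino)-1,1'-binaphthyl, Cs2CO3, toluene, 90 °C) should then give 13.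

Step 7. The metathesis may show poor site selectivity, with cleavage at the internal trisubstituted olefins and chain scission, or may stall. The fallback oxidises the terminal E-methyl instead; it sets out from 13 and comes back at 17. Allylic oxidation (SeO2 cat., t-BuOOH, salicylic acid, CH2Cl2, rt; then NaBH4 to reduce over-oxidised aldehyde) should give (2E,6E,10E)-13-[(2R)-6-(methoxymethoxy)-2,8-dimethyl-3,4-dihydro-2H-chromen-2-yl]-2,6,10-trimethyltrideca-2,6,10-trien-1-ol F4. MnO2 in CH2Cl2 should give the corresponding E-enal F5. Pinnick oxidation (NaClO2, NaH2PO4, 2-methyl-2-butene, t-BuOH/H2O) should give acid 17, which is isolated and carried through the acid stage of step 8.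

Step 2. Competing SN2′ attack, O-alkylation or elimination of the allylic bromide may give poor mass return of 6; the same fallback also removes the dependence on the enantioselectivity of step 3. It uses a sulfone carbanion and a chiral-pool epoxide; it sets out from 4 and comes back at diol 8, replacing steps 2 to 4. Bromide 4 with PhSO2Na in DMF should give (2E,6E)-farnesyl phenyl sulfone F6. Deprotonation (n-BuLi, THF/DMPU, −78 °C) gives the lithiated sulfone F7, used in excess so that the first equivalent deprotonates the hydroxyl. F7 should open commercial (S)-2-methylglycidol (OC[C@@]1(C)CO1) at its CH2 to give (2R,5E,9E)-2,6,10,14-tetramethyl-4-(phenylsulfonyl)pentadeca-5,9,13-triene-1,2-diol F8 as a mixture of epimers at the sulfonyl carbon. Reductive desulfonylation (PdCl2(dppp) cat., LiEt3BH, THF, 0 °C) should give 8.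

**Further compounds**

F1 | step 6 | 2-chloro-5-(methoxymethoxy)-1,3-dimethylbenzene | COCOc1cc(C)c(Cl)c(C)c1
F2 | step 6 | [2-chloro-5-(methoxymethoxy)-3-methylbenzyl]potassium | COCOc1cc(C)c(Cl)c(C[K])c1
F3 | step 6 | (3R,6E,10E)-1-[2-chloro-5-(methoxymethoxy)-3-methylphenyl]-3,7,11,15-tetramethylhexadeca-6,10,14-trien-3-ol | CC(C)=CCC/C(C)=C/CC/C(C)=C/CC[C@@](C)(O)CCc1cc(OCOC)cc(C)c1Cl
F4 | step 7 | (2E,6E,10E)-13-[(2R)-6-(methoxymethoxy)-2,8-dimethyl-3,4-dihydro-2H-chromen-2-yl]-2,6,10-trimethyltrideca-2,6,10-trien-1-ol | OC/C(C)=C/CC/C(C)=C/CC/C(C)=C/CC[C@]1(C)CCc2cc(OCOC)cc(C)c2O1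
F5 | step 7 | (2E,6E,10E)-13-[(2R)-6-(methoxymethoxy)-2,8-dimethyl-3,4-dihydro-2H-chromen-2-yl]-2,6,10-trimethyltrideca-2,6,10-trienal | O=C/C(C)=C/CC/C(C)=C/CC/C(C)=C/CC[C@]1(C)CCc2cc(OCOC)cc(C)c2O1
F6 | step 2 | (2E,6E)-farnesyl phenyl sulfone | CC(C)=CCC/C(C)=C/CC/C(C)=C/CS(=O)(=O)c1ccccc1
F7 | step 2 | lithiated (2E,6E)-farnesyl phenyl sulfone | CC(C)=CCC/C(C)=C/CC/C(C)=C/C([Li])S(=O)(=O)c1ccccc1
F8 | step 2 | (2R,5E,9E)-2,6,10,14-tetramethyl-4-(phenylsulfonyl)pentadeca-5,9,13-triene-1,2-diol (epimers at the sulfonyl carbon) | CC(C)=CCC/C(C)=C/CC/C(C)=C/C(C[C@@](C)(O)CO)S(=O)(=O)c1ccccc1
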